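**Retrosynthetic overview**
The strategy rests on the acyclic C7(OH)–C8(O-aryl) pair that joins ring A (the 4-hydroxy-3,5-dimethoxyphenyl ring on C7) through O4' to ring B (the 2,6-dimethoxyphenyl ether on C8). One oxidation level lower, this pair is the trisubstituted Z aryl enol ether C7=C8(O4'–ring B)–C9.
Last disconnections: the three silyl ethers (buffered fluoride) and the C1'–C7' bond of the E-propenol arm on ring B (Suzuki–Miyaura coupling of a ring B bromide with an E alkenylboronate).
Key disconnection: C8–H and C7–O are taken off together, leading back to the Z enol ether; forward, one asymmetric syn hydroboration–oxidation with IpcBH2 sets 7S and 8R.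
The enol ether comes from a Z α-aryloxy enoate, made by ester aldol addition and E1cB dehydration (C7–C8) of an aryloxyacetate, which is made by Williamson etherification (O4'–C8).
No ring is formed; the bonds are made in the order O4'–C8, C7–C8, H and O across C7=C8, then C1'–C7'.

Key step: step 7

Assumption (remark on the chemistry): the π-face preferred by IpcBH2 on this enol ether is assigned by analogy with simple trisubstituted alkenes, for which the reagent made from (+)-α-pinene delivers oxygen to the face that corresponds here to 7S. If the opposite sense were found, the reagent from (−)-α-pinene would be used with no other change.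

**Step 1**
Reactants: 1 4-bromo-2,6-dimethoxyphenol; 2 ethyl bromoacetate
Product: 3 ethyl (4-bromo-2,6-dimethoxyphenoxy)acetate
Conditions: K2CO3, acetone, reflux
Reagents that add atoms: none
Why: Williamson ether synthesis, in which the phenoxide of 1 displaces the primary α-bromo ester bromide by SN2 and forms the O4'–C8 bond while the aryl bromide stays inert.

**Step 2**
Reactants: 4 syringaldehyde
Product: 5 3,5-dimethoxy-4-(triisopropylsilyloxy)benzaldehyde
Conditions: TIPSCl, imidazole, DMAP (cat.), DMF, 40 °C
Reagents that add atoms: triisopropylsilyl chloride, CC(C)[Si](Cl)(C(C)C)C(C)C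
Why: Silylation of a phenol with a silyl chloride and imidazole; the bulky TIPS ether, shielded by the two flanking methoxy groups, should survive the enolate, hydride, borane and aqueous phosphate steps and blocks quinone methide formation once C7 carries oxygen.

**Step 3**
Reactants: 3 ethyl (4-bromo-2,6-dimethoxyphenoxy)acetate; 5 3,5-dimethoxy-4-(triisopropylsilyloxy)benzaldehyde
Product: 7 ethyl 2-(4-bromo-2,6-dimethoxyphenoxy)-3-hydroxy-3-[3,5-dimethoxy-4-(triisopropylsilyloxy)phenyl]propanoate as a racemic syn/anti mixture, via lithium enolate 6 (not isolated)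
Conditions: LiN(i-Pr)2, THF, −78 °C; then 5, −78 °C; AcOH quench
Reagents that add atoms: lithium diisopropylamide, CC(C)N([Li])C(C)C (its lithium stays only in enolate 6)
Why: Ester enolate aldol addition, in which the amide base deprotonates 3 at C8 at low temperature without touching the aryl bromide and the enolate adds to the non-enolisable aldehyde 5 to form the C7–C8 bond; the two new stereocenters need no control because step 4 erases both.

**Step 4**
Reactants: 7 the aldol adduct (diastereomer mixture)
Product: 9 ethyl (Z)-2-(4-bromo-2,6-dimethoxyphenoxy)-3-[3,5-dimethoxy-4-(triisopropylsilyloxy)phenyl]prop-2-enoate, via benzylic mesylate 8 (not isolated)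
Conditions: MsCl, Et3N, CH2Cl2, 0 °C; then DBU, 0 °C to rt
Reagents that add atoms: methanesulfonyl chloride, CS(=O)(=O)Cl (its CH3SO2 group stays only in mesylate 8)
Why: Mesylation of the benzylic alcohol followed by base-induced E1cB elimination through the ester enolate, which is stereoconvergent because both diastereomers of 8 pass through the same kind of enolate and should collapse mainly to the more stable Z enoate (ring A trans to the ester, cis to the aryloxy group), the minor E isomer being removed by chromatography or crystallisation.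

**Step 5**
Reactants: 9 the Z α-aryloxy enoate
Product: 10 (Z)-2-(4-bromo-2,6-dimethoxyphenoxy)-3-[3,5-dimethoxy-4-(triisopropylsilyloxy)phenyl]prop-2-en-1-ol
Conditions: i-Bu2AlH, CH2Cl2, −78 °C; aq potassium sodium tartrate work-up
Reagents that add atoms: none
Why: 1,2-Reduction of an α,β-unsaturated ester to the allylic alcohol with a dialkylaluminium hydride at low temperature, which leaves the enol ether double bond, the aryl bromide and the silyl ether untouched; the acid-sensitive enol ether 10 would be purified on base-washed silica, where any remaining E isomer is also removed.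

**Step 6**
Reactants: 10 the Z allylic alcohol
Product: 11 the tert-butyldimethylsilyl ether of 10, (Z)-ArCH=C(OAr')CH2OTBS with Ar = 3,5-dimethoxy-4-(triisopropylsilyloxy)phenyl and Ar' = 4-bromo-2,6-dimethoxyphenyl
Conditions: TBSCl, imidazole, CH2Cl2, 0 °C to rt
Reagents that add atoms: tert-butyldimethylsilyl chloride, CC(C)(C)[Si](C)(C)Cl
Why: Standard silylation of a primary alcohol, which removes the acidic O–H before the borane step and gives the geometrically pure Z enol ether substrate.

**Step 7**
Reactants: 11 the Z enol ether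
Product: 13 (1S,2R)-2-(4-bromo-2,6-dimethoxyphenoxy)-3-(tert-butyldimethylsilyloxy)-1-[3,5-dimethoxy-4-(triisopropylsilyloxy)phenyl]propan-1-ol (7S,8R erythro), via C7 isopinocampheylborane 12 (not isolated)
Conditions: IpcBH2 [made from (+)-α-pinene, freed beforehand from its TMEDA adduct], THF, −25 °C; then aq NaOAc, 30% H2O2, 0 °C to rt
Reagents that add atoms: hydrogen peroxide, OO (gives the C7 oxygen); monoisopinocampheylborane from (+)-α-pinene, C[C@H]1[C@H]([BH2])C[C@@H]2C[C@H]1C2(C)C (gives the C8 hydrogen; its boron and isopinocampheyl group stay only in borane 12)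
Why: Proposed new method: the B–H bond of IpcBH2 should add across C7=C8 of 11 through a concerted four-centre transition state, with boron going to C7 (the less substituted carbon and the nucleophilic β-carbon of the enol ether, a bias expected to outweigh the weaker opposite pull of the electron-rich ring A) and hydrogen to C8 on the same face, after which peroxide oxidation moves C7 from boron to oxygen with retention. The closest known reaction type is the Brown asymmetric hydroboration–oxidation of trisubstituted alkenes and of cyclic enol ethers with isopinocampheylboranes, which has not been shown on an acyclic trisubstituted aryl enol ether. No ring closes in this step. C7 and C8 are created together: their erythro relation follows from syn addition to the Z alkene (ring A trans to C9) plus retentive oxidation, and their absolute 7S,8R configuration from the face chosen by the isopinocampheyl group of the reagent made from (+)-α-pinene. The step needs π-face selectivity (reagent control), regioselectivity (secured by the enol ether polarisation and the substitution pattern) and diastereoselectivity (secured by the geometric purity of 11). β-Elimination of the ring B aryloxide from the β-aryloxyborane 12 is the main side reaction and should be held back by the low temperature and by oxidising in the same pot under acetate buffer.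

**Step 8**
Reactants: 13 the 7S,8R aryl bromide; 14 (E)-3-(tert-butyldimethylsilyloxy)prop-1-enylboronic acid pinacol ester
Product: 15 (1S,2R)-3-(tert-butyldimethylsilyloxy)-2-{4-[(E)-3-(tert-butyldimethylsilyloxy)prop-1-enyl]-2,6-dimethoxyphenoxy}-1-[3,5-dimethoxy-4-(triisopropylsilyloxy)phenyl]propan-1-ol
Conditions: Pd(OAc)2, SPhos, K3PO4, THF/H2O, 50 °C
Reagents that add atoms: none
Why: Suzuki–Miyaura cross-coupling of the unhindered ring B aryl bromide with an E alkenylboronate, which forms C1'–C7' with retention of alkene geometry; the mild phosphate base at moderate temperature should leave the silyl ethers and the C7/C8 stereocenters untouched.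

**Step 9**
Reactants: 15 the fully silylated compound
Product: 16 (1S,2R)-1-(4-hydroxy-3,5-dimethoxyphenyl)-2-{4-[(E)-3-hydroxyprop-1-enyl]-2,6-dimethoxyphenoxy}propane-1,3-diol (CNP0207964.1)
Conditions: Bu4NF, AcOH (1:1), THF, 0 °C to rt
Reagents that add atoms: none
Why: Fluoride-mediated cleavage of the aryl TIPS ether and both TBS ethers, buffered with acetic acid so that the freed phenol is never held as a phenoxide that could expel the C7 hydroxyl as a quinone methide and scramble C7.

**Compound list**
1 | 4-bromo-2,6-dimethoxyphenol | COc1cc(Br)cc(OC)c1O | starting material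
2 | ethyl bromoacetate | CCOC(=O)CBr | starting material
3 | ethyl (4-bromo-2,6-dimethoxyphenoxy)acetate | CCOC(=O)COc1c(OC)cc(Br)cc1OC | intermediate
4 | syringaldehyde (4-hydroxy-3,5-dimethoxybenzaldehyde) | COc1cc(C=O)cc(OC)c1O | starting material
5 | 3,5-dimethoxy-4-(triisopropylsilyloxy)benzaldehyde | COc1cc(C=O)cc(OC)c1O[Si](C(C)C)(C(C)C)C(C)C | intermediate
6 | lithium enolate of 3 (enolate geometry not specified) | CCOC(O[Li])=COc1c(OC)cc(Br)cc1OC | intermediate
7 | ethyl 2-(4-bromo-2,6-dimethoxyphenoxy)-3-hydroxy-3-[3,5-dimethoxy-4-(triisopropylsilyloxy)phenyl]propanoate, racemic syn/anti mixture | CCOC(=O)C(Oc1c(OC)cc(Br)cc1OC)C(O)c1cc(OC)c(O[Si](C(C)C)(C(C)C)C(C)C)c(OC)c1 | intermediate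
8 | benzylic methanesulfonate of 7, diastereomer mixture | CCOC(=O)C(Oc1c(OC)cc(Br)cc1OC)C(OS(C)(=O)=O)c1cc(OC)c(O[Si](C(C)C)(C(C)C)C(C)C)c(OC)c1 | intermediate
9 | ethyl (Z)-2-(4-bromo-2,6-dimethoxyphenoxy)-3-[3,5-dimethoxy-4-(triisopropylsilyloxy)phenyl]prop-2-enoate | CCOC(=O)/C(Oc1c(OC)cc(Br)cc1OC)=C/c1cc(OC)c(O[Si](C(C)C)(C(C)C)C(C)C)c(OC)c1 | intermediate
10 | (Z)-2-(4-bromo-2,6-dimethoxyphenoxy)-3-[3,5-dimethoxy-4-(triisopropylsilyloxy)phenyl]prop-2-en-1-ol | OC/C(Oc1c(OC)cc(Br)cc1OC)=C/c1cc(OC)c(O[Si](C(C)C)(C(C)C)C(C)C)c(OC)c1 | intermediate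
11 | tert-butyldimethylsilyl ether of 10, the Z enol ether substrate | CC(C)(C)[Si](C)(C)OC/C(Oc1c(OC)cc(Br)cc1OC)=C/c1cc(OC)c(O[Si](C(C)C)(C(C)C)C(C)C)c(OC)c1 | intermediate
12 | C7 (isopinocampheyl)borane adduct of 11, boron on C7 and the new hydrogen on C8 on the same face | COc1cc([C@H]([BH][C@@H]2C[C@@H]3C[C@H]([C@H]2C)C3(C)C)[C@@H](CO[Si](C)(C)C(C)(C)C)Oc2c(OC)cc(Br)cc2OC)cc(OC)c1O[Si](C(C)C)(C(C)C)C(C)C | intermediate
13 | (1S,2R)-2-(4-bromo-2,6-dimethoxyphenoxy)-3-(tert-butyldimethylsilyloxy)-1-[3,5-dimethoxy-4-(triisopropylsilyloxy)phenyl]propan-1-ol | COc1cc([C@H](O)[C@@H](CO[Si](C)(C)C(C)(C)C)Oc2c(OC)cc(Br)cc2OC)cc(OC)c1O[Si](C(C)C)(C(C)C)C(C)C | intermediate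
14 | (E)-3-(tert-butyldimethylsilyloxy)prop-1-enylboronic acid pinacol ester | CC(C)(C)[Si](C)(C)OC/C=C/B1OC(C)(C)C(C)(C)O1 | starting material
15 | (1S,2R)-3-(tert-butyldimethylsilyloxy)-2-{4-[(E)-3-(tert-butyldimethylsilyloxy)prop-1-enyl]-2,6-dimethoxyphenoxy}-1-[3,5-dimethoxy-4-(triisopropylsilyloxy)phenyl]propan-1-ol | COc1cc([C@H](O)[C@@H](CO[Si](C)(C)C(C)(C)C)Oc2c(OC)cc(/C=C/CO[Si](C)(C)C(C)(C)C)cc2OC)cc(OC)c1O[Si](C(C)C)(C(C)C)C(C)C | intermediate
16 | (1S,2R)-1-(4-hydroxy-3,5-dimethoxyphenyl)-2-{4-[(E)-3-hydroxyprop-1-enyl]-2,6-dimethoxyphenoxy}propane-1,3-diol | COc1cc([C@H](O)[C@@H](CO)Oc2c(OC)cc(/C=C/CO)cc2OC)cc(OC)c1O | target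

**Totals**
Total step count: 9
Longest linear sequence: 8 steps (1 or 4 to 16; steps 1 and 2 are parallel)

**Steps most likely to fail**

Step 7. The hydroboration could fail through poor π-facial discrimination, sluggish addition to the hindered enol ether, or β-elimination of the aryloxide from the β-aryloxyborane. The C7/C8 pair would then be built by auxiliary-controlled aldol chemistry, setting out from phenol 1 and aldehyde 5 and coming back at 13. Phenol 1 is O-alkylated with commercial (S)-4-benzyl-3-(chloroacetyl)oxazolidin-2-one (K2CO3, NaI cat., acetone) to give (S)-4-benzyl-3-[(4-bromo-2,6-dimethoxyphenoxy)acetyl]oxazolidin-2-one F1. Its dibutylboron enolate (Bu2BOTf, i-Pr2NEt, CH2Cl2, −78 to 0 °C) adds to 5 in an Evans syn glycolate aldol reaction to give the syn aldol adduct F2, which already has the required configuration at C8. LiBH4 (THF, MeOH, 0 °C) removes the auxiliary reductively to give the (7R,8R)-threo diol F3. TBSCl and imidazole silylate the primary hydroxyl to give the threo silyl ether F4, the C7 epimer of 13. Mitsunobu inversion at C7 with 4-nitrobenzoic acid (PPh3, DIAD, THF, 0 °C) gives the (7S,8R) 4-nitrobenzoate F5, and brief methanolysis (K2CO3, MeOH, 0 °C) releases 13. Because the auxiliary fixes C8, any loss of integrity at C7 during the inversion would give only the separable threo diastereomer and not the enantiomer.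

Step 4. The dehydration could fail through ionisation of the electron-rich benzylic mesylate (substitution, or desilylation toward a quinone methide) or through an incomplete bias toward the Z geometry. The C7=C8 bond would then be made by olefination, setting out from phenol 1 and aldehyde 5 and coming back at enoate 9. Rh2(OAc)4-catalysed O–H insertion of the carbenoid from ethyl diazo(diethoxyphosphoryl)acetate into 1 (toluene, 80 °C) gives ethyl (4-bromo-2,6-dimethoxyphenoxy)(diethoxyphosphoryl)acetate F6. Its Horner–Wadsworth–Emmons reaction with 5 (LiN(SiMe3)2, THF, −78 °C to rt) gives 9 without any benzylic leaving group. Residual E enoate from either entry would be equilibrated to the more stable Z isomer (catalytic PhSSPh under visible light, or catalytic I2) before the reduction.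

Step 8. The coupling could fail through base-induced loss of the aryl silyl ether, which would expose the p-hydroxybenzyl alcohol to quinone methide chemistry, or through protodeboronation of 14. The arm would then be built in two stages under water-free amine-base conditions, setting out from bromide 13 and coming back at target 16. Heck reaction of 13 with methyl acrylate (Pd2(dba)3, P(t-Bu)3, Cy2NMe, dioxane, 70 °C) gives the (E)-methyl cinnamate F7. Reduction with i-Bu2AlH (CH2Cl2, −78 °C) gives the (E)-allylic alcohol F8, which carries only the C9 TBS and phenolic TIPS groups and is desilylated under the conditions of step 9 to give 16.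

**Further compounds**
F1 | step 7 | (S)-4-benzyl-3-[(4-bromo-2,6-dimethoxyphenoxy)acetyl]oxazolidin-2-one | O=C(COc1c(OC)cc(Br)cc1OC)N1[C@@H](Cc2ccccc2)COC1=O
F2 | step 7 | (4S)-4-benzyl-3-{(2S,3R)-2-(4-bromo-2,6-dimethoxyphenoxy)-3-hydroxy-3-[3,5-dimethoxy-4-(triisopropylsilyloxy)phenyl]propanoyl}oxazolidin-2-one, syn aldol adduct | O=C([C@@H](Oc1c(OC)cc(Br)cc1OC)[C@H](O)c1cc(OC)c(O[Si](C(C)C)(C(C)C)C(C)C)c(OC)c1)N1[C@@H](Cc2ccccc2)COC1=O
F3 | step 7 | (1R,2R)-2-(4-bromo-2,6-dimethoxyphenoxy)-1-[3,5-dimethoxy-4-(triisopropylsilyloxy)phenyl]propane-1,3-diol, threo diol | COc1cc([C@@H](O)[C@@H](CO)Oc2c(OC)cc(Br)cc2OC)cc(OC)c1O[Si](C(C)C)(C(C)C)C(C)C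
F4 | step 7 | (1R,2R)-2-(4-bromo-2,6-dimethoxyphenoxy)-3-(tert-butyldimethylsilyloxy)-1-[3,5-dimethoxy-4-(triisopropylsilyloxy)phenyl]propan-1-ol, C7 epimer of 13 | COc1cc([C@@H](O)[C@@H](CO[Si](C)(C)C(C)(C)C)Oc2c(OC)cc(Br)cc2OC)cc(OC)c1O[Si](C(C)C)(C(C)C)C(C)C
F5 | step 7 | (7S,8R) 4-nitrobenzoate of 13 | COc1cc([C@H](OC(=O)c2ccc(cc2)[N+](=O)[O-])[C@@H](CO[Si](C)(C)C(C)(C)C)Oc2c(OC)cc(Br)cc2OC)cc(OC)c1O[Si](C(C)C)(C(C)C)C(C)C
F6 | step 4 | ethyl (4-bromo-2,6-dimethoxyphenoxy)(diethoxyphosphoryl)acetate | CCOC(=O)C(Oc1c(OC)cc(Br)cc1OC)P(=O)(OCC)OCC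
F7 | step 8 | methyl (E)-3-[4-({(1S,2R)-3-(tert-butyldimethylsilyloxy)-1-hydroxy-1-[3,5-dimethoxy-4-(triisopropylsilyloxy)phenyl]propan-2-yl}oxy)-3,5-dimethoxyphenyl]prop-2-enoate | COc1cc([C@H](O)[C@@H](CO[Si](C)(C)C(C)(C)C)Oc2c(OC)cc(/C=C/C(=O)OC)cc2OC)cc(OC)c1O[Si](C(C)C)(C(C)C)C(C)C
F8 | step 8 | (1S,2R)-3-(tert-butyldimethylsilyloxy)-2-{4-[(E)-3-hydroxyprop-1-enyl]-2,6-dimethoxyphenoxy}-1-[3,5-dimethoxy-4-(triisopropylsilyloxy)phenyl]propan-1-ol | COc1cc([C@H](O)[C@@H](CO[Si](C)(C)C(C)(C)C)Oc2c(OC)cc(/C=C/CO)cc2OC)cc(OC)c1O[Si](C(C)C)(C(C)C)C(C)C
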